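**Assumptions (one line each)**
- 5-Methylhex-4-enal is taken as a catalogue compound.
- The sense of induction in step 5 is assigned by analogy with BINOL–boronate additions to simple (E)-enones; the catalyst antipode that delivers to the β-Re face is the one used, written below as (S).

**Retrosynthetic overview**
1. Target ⇐ its aryl methyl ether by thiolate O-demethylation. No ring is constructed at any stage; the target is acyclic and the benzene ring is bought.
2. C2 quaternary centre ⇐ C-prenylation of the α-methyl aryl ketone enolate, with 1,2-induction from C3.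
3. C3 and its isopropenyl group ⇐ BINOL-catalysed conjugate isopropenylboration of an (E)-α-methyl aryl enone (new, catalyst-controlled, metal-free).
4. Enone ⇐ Wittig reaction of an α-methyl acyl ylide with a δ-keto aldehyde, then methylenation of the methyl ketone to give the 3-methylbut-3-enyl arm.
5. C4, the first stereocentre ⇐ prolinol-ether-catalysed Michael addition of 5-methylhex-4-enal to methyl vinyl ketone, both achiral.

**Route**

Step 1
Reactants: 1 (5-methylhex-4-enal); 2 (methyl vinyl ketone)
Product: 3, (S)-2-(3-methylbut-2-en-1-yl)-5-oxohexanal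
Conditions: (S)-2-(methoxydiphenylmethyl)pyrrolidine (5 mol%), ethyl 3,4-dihydroxybenzoate (20 mol%), neat, 4 °C, 36 h; short silica plug, used crude
Reagents that add atoms: methyl vinyl ketone (2), C=CC(C)=O
Why: Enamine-catalysed Michael addition of a linear aldehyde to an enone (the catechol co-catalyst activates MVK by H-bonding); the CPh2OMe group of the (S)-catalyst shields one face of the anti-enamine, so C–C bond formation on the open face gives the (S)-α-stereocentre, which becomes C4 of the target.

Step 2
Reactants: 4 (ethyltriphenylphosphonium bromide); 5 (3-methoxybenzoyl chloride)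
Product: 6, 1-(3-methoxyphenyl)-2-(triphenyl-λ5-phosphanylidene)propan-1-one (stabilised ylide, achiral)
Conditions: 4 (2 equiv), n-BuLi (2 equiv), THF, 0 °C; then 5 (1 equiv), −78 °C → rt
Reagents that add atoms: ethyltriphenylphosphonium bromide (4), CC[P+](c1ccccc1)(c1ccccc1)c1ccccc1.[Br-]; 3-methoxybenzoyl chloride (5), COc1cccc(c1)C(Cl)=O
Why: Bestmann C-acylation of ethylidenetriphenylphosphorane with an aroyl chloride; the second equivalent of ylide deprotonates the acylphosphonium salt (transylidation) to give the α-methyl acyl ylide; no stereocentre is involved.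

Step 3
Reactants: 3 (keto-aldehyde); 6 (acyl ylide)
Product: 7, (S,E)-1-(3-methoxyphenyl)-2-methyl-4-(3-methylbut-2-en-1-yl)oct-2-ene-1,7-dione
Conditions: PhMe, 90 °C, 16–24 h
Reagents that add atoms: ylide 6, COc1cccc(c1)C(=O)C(C)=P(c1ccccc1)(c1ccccc1)c1ccccc1
Why: Wittig olefination with a stabilised ylide is neutral, so the α-stereocentre is not epimerised and the δ-keto aldehyde does not undergo aldol cyclisation; it is aldehyde-selective (the methyl ketone is inert) and E-selective for the trisubstituted enone.

Step 4
Reactants: 7 (enone–methyl ketone); 8 (methyltriphenylphosphonium bromide)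
Product: 9, (S,E)-1-(3-methoxyphenyl)-2,7-dimethyl-4-(3-methylbut-2-en-1-yl)octa-2,7-dien-1-one
Conditions: 8 (1.3 equiv), KOt-Bu (1.25 equiv), THF, −20 → 0 °C
Reagents that add atoms: methyltriphenylphosphonium bromide (8), C[P+](c1ccccc1)(c1ccccc1)c1ccccc1.[Br-] (supplies CH2)
Why: Wittig methylenation is much faster at the unhindered methyl ketone than at the cross-conjugated, α-branched aryl enone carbonyl; C4–H is held in the alkene plane by A(1,3) strain with the C2 methyl, so vinylogous enolisation and loss of the C4 stereocentre are disfavoured.

Step 5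
Reactants: 9 (dienone); 10 (potassium isopropenyltrifluoroborate)
Product: 11, (3R,4S)-1-(3-methoxyphenyl)-2,7-dimethyl-4-(3-methylbut-2-en-1-yl)-3-(prop-1-en-2-yl)oct-7-en-1-one, as a mixture of C2 epimers. C3 has the same spatial arrangement as C3 (S) of the target; the descriptor is R here only because C2 is not yet quaternary.
Conditions: (S)-3,3′-bis(pentafluorophenyl)-BINOL (20 mol%), 10 (3 equiv), 4 Å MS, PhMe, 90 °C; aqueous work-up
Reagents that add atoms: potassium isopropenyltrifluoroborate (10), C=C(C)[B-](F)(F)F.[K+]
Why: Proposed new method: diol-organocatalysed conjugate 2-propenylboration of an α-methyl (trisubstituted) acyclic enone — the electron-poor BINOL displaces fluoride (sieves) to give a chiral, Lewis-acidic BINOL isopropenylboronate that binds the ketone oxygen of the s-cis enone and transfers the isopropenyl group intramolecularly through a six-membered chair-like transition state, with one 3-C6F5 arm blocking the β-Si face so that bond formation on the β-Re face sets C3 under catalyst control (C4 exerts almost no bias because its two CH2 arms are nearly isosteric); the α-methyl sits on the open edge of the chair, twisting of the aryl ring relieves the Ar/Me strain of the s-cis conformer, and the boron enolate is protonated on work-up so the scrambled C2 is irrelevant; the closest known reaction is the BINOL-catalysed conjugate addition of alkenylboronates or trifluoroborates to α-unsubstituted β-substituted enones.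

Step 6
Reactants: 11 (α-methyl ketone, C2 epimers); 12 (prenyl bromide)
Product: 13, (2S,3S,4S)-1-(3-methoxyphenyl)-2,7-dimethyl-2,4-bis(3-methylbut-2-en-1-yl)-3-(prop-1-en-2-yl)oct-7-en-1-one
Conditions: LDA (1.3 equiv), THF, −78 → 0 °C; then DMPU, 12 (2 equiv), −78 → 0 °C
Reagents that add atoms: prenyl bromide (12), CC(C)=CCBr
Why: Enolate C-alkylation of an α-branched aryl ketone with a reactive allylic bromide (both C2 epimers converge on one enolate); allylic strain places C3–H in the enolate plane and the electrophile approaches anti to the bulky C4 branch, on the isopropenyl side, which gives (2S) by 1,2-induction. The selectivity is expected to be moderate, with the minor epimer removed by chromatography.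

Step 7
Reactants: 13 (aryl methyl ether)
Product: 14, (2S,3S,4S)-1-(3-hydroxyphenyl)-2,7-dimethyl-2,4-bis(3-methylbut-2-en-1-yl)-3-(prop-1-en-2-yl)oct-7-en-1-one
Conditions: NaSEt (5 equiv), degassed DMF, 120 °C; aq. NH4Cl
Reagents that add atoms: none
Why: SN2 O-demethylation of an aryl methyl ether by thiolate is non-acidic, so the prenyl and isopropenyl alkenes are not protonated or cyclised; the ketone is non-enolisable and none of the three stereocentres is epimerisable.

**Compound list**
1 | 5-methylhex-4-enal | CC(C)=CCCC=O | starting material
2 | methyl vinyl ketone (but-3-en-2-one) | C=CC(C)=O | starting material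
3 | (S)-2-(3-methylbut-2-en-1-yl)-5-oxohexanal | O=C[C@H](CC=C(C)C)CCC(C)=O | intermediate
4 | ethyltriphenylphosphonium bromide | CC[P+](c1ccccc1)(c1ccccc1)c1ccccc1.[Br-] | starting material
5 | 3-methoxybenzoyl chloride | COc1cccc(c1)C(Cl)=O | starting material
6 | 1-(3-methoxyphenyl)-2-(triphenyl-λ5-phosphanylidene)propan-1-one | COc1cccc(c1)C(=O)C(C)=P(c1ccccc1)(c1ccccc1)c1ccccc1 | intermediate
7 | (S,E)-1-(3-methoxyphenyl)-2-methyl-4-(3-methylbut-2-en-1-yl)oct-2-ene-1,7-dione | COc1cccc(c1)C(=O)/C(C)=C/[C@H](CC=C(C)C)CCC(C)=O | intermediate
8 | methyltriphenylphosphonium bromide | C[P+](c1ccccc1)(c1ccccc1)c1ccccc1.[Br-] | starting material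
9 | (S,E)-1-(3-methoxyphenyl)-2,7-dimethyl-4-(3-methylbut-2-en-1-yl)octa-2,7-dien-1-one | COc1cccc(c1)C(=O)/C(C)=C/[C@H](CC=C(C)C)CCC(C)=C | intermediate
10 | potassium isopropenyltrifluoroborate | C=C(C)[B-](F)(F)F.[K+] | starting material
11 | (3R,4S)-1-(3-methoxyphenyl)-2,7-dimethyl-4-(3-methylbut-2-en-1-yl)-3-(prop-1-en-2-yl)oct-7-en-1-one (C2 epimer mixture) | C=C(C)CC[C@@H](CC=C(C)C)[C@@H](C(=C)C)C(C)C(=O)c1cccc(OC)c1 | intermediate
12 | prenyl bromide (1-bromo-3-methylbut-2-ene) | CC(C)=CCBr | starting material
13 | (2S,3S,4S)-1-(3-methoxyphenyl)-2,7-dimethyl-2,4-bis(3-methylbut-2-en-1-yl)-3-(prop-1-en-2-yl)oct-7-en-1-one | C=C(C)CC[C@@H](CC=C(C)C)[C@@H](C(=C)C)[C@](C)(CC=C(C)C)C(=O)c1cccc(OC)c1 | intermediate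
14 | (2S,3S,4S)-1-(3-hydroxyphenyl)-2,7-dimethyl-2,4-bis(3-methylbut-2-en-1-yl)-3-(prop-1-en-2-yl)oct-7-en-1-one | C=C(C)CC[C@@H](CC=C(C)C)[C@@H](C(=C)C)[C@](C)(CC=C(C)C)C(=O)c1cccc(O)c1 | target

**Totals**
- Total steps: 7
- Longest linear sequence: 6 (steps 1, 3, 4, 5, 6, 7)

**Three steps most likely to fail, with fallbacks**
1. **Step 5 (proposed new organocatalytic isopropenylboration).** The α-methyl enone may be too hindered or too reluctant to adopt the s-cis conformer, and the catalyst may not override the substrate. Fallback with known chemistry: build the α-unsubstituted enone instead (Wittig of 3 with 1-(3-methoxyphenyl)-2-(triphenylphosphoranylidene)ethanone, then methylenation), add the isopropenyl group by Rh(I)/chiral bisphosphine-catalysed Hayashi–Miyaura 1,4-addition of 10, then α-methylate (LDA, MeI) to converge on 11.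
2. **Step 6 (quaternary prenylation).** Risks are sluggish alkylation, O-alkylation and only moderate diastereoselectivity at C2. Fallback: trap the enolate of 11 with allyl chloroformate to give the allyl enol carbonate, carry out a ligand-controlled Pd-catalysed decarboxylative asymmetric allylic alkylation to set the quaternary centre, then convert allyl to prenyl by cross-metathesis with 2-methylbut-2-ene (the 1,1-disubstituted and trisubstituted alkenes are inert).
3. **Step 3 (Wittig of the hindered α-methyl acyl ylide with the sensitive α-chiral δ-keto aldehyde).** Risks are slow reaction and erosion of C4 on prolonged heating. Fallback: aldehyde-selective boron aldol of 3′-methoxypropiophenone (Cy2BCl, Et3N, −78 °C) with 3, followed by dehydration (MsCl/Et3N, then DBU) to the (E)-enone 7.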